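## Structural features

The target is an aryltetralin lignan: an aromatic ring A (C4a, C5, C6, C7, C8, C8a) is fused through C4a and C8a to a saturated six-membered ring B (C1 to C4), and a 3,4,5-trimethoxyphenyl ring C is attached to C1. C2 and C3 carry the hydroxymethyl carbons C9 and C10, C4 is an unsubstituted benzylic CH2, and ring A bears a methyl ether on C6 and free hydroxyls on C7 and C8; this numbering is used for all intermediates as well. The three stereocentres C1 (S), C2 (R) and C3 (S) stand side by side on ring B, with ring C trans to C9 and with C9 cis to C10. The fragile groups are the C7/C8 catechol, which is oxidised to the o-quinone by air under base and binds metal ions, the C9/C10 1,4-diol, which can close to a tetrahydrofuran under acid, and the doubly benzylic C1–H. Ring A is pentasubstituted with three different oxygen functions in a row, so its pattern is best taken from a benzoate that already has it, and the two phenols must stay distinguishable from four methyl ethers until the end. The real difficulty is the 1,2-trans-2,3-cis array: C1 lies peri to the C8 oxygen and has no activating neighbour once ring B exists, and the cis relation of C9 and C10 is not the one that two free substituents on C2 and C3 would adopt on equilibration. The key step exploits the fact that C4 is the only ring B carbon without a substituent and sits between C3 and the aryl carbon C4a, which is para to the C7 oxygen: without C4, ring B shrinks to an indan-1-one whose carbonyl carbon is C3 and in which the trans C1/C2 pair is the stable one, and putting C4 back by diazoalkane insertion needs exactly this electron-rich C4a to migrate. The C3 ketone left by the insertion is then the point at which C10 is attached, and a lactone between C9 and C10 turns the cis relation into the preferred ring fusion.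

## Logic of the disconnections

21 from 20. The two O–CH2Ph bonds on the C7 and C8 oxygens are cut. The catechol is the most sensitive part, so it is unmasked last and under neutral conditions. The gain is that every earlier intermediate is a stable polyether. The demand is that the final hydrogenolysis meets no other cleavable benzylic C–O bond, which holds because C1 and C4 carry only C–C and C–H bonds.

20 from 19. The C9 and C10 hydroxyls are joined through a C10(=O)–O–C9 lactone. Inside this five-membered ring the cis relation of C9 and C10 is the preferred fusion, and C3 becomes α to a carbonyl and therefore adjustable. The gain is that C3 need not be set by a kinetic reaction. The demand is that the hydride opens the lactone faster than it enolises it.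

19 from 17 (through 18). The C3–H and C4–H bonds are removed to give a C3=C4 double bond conjugated with ring A and the lactone carbonyl. Such an alkene comes directly from a C3 ketone by way of its enol derivative. The gain is one stereocentre fewer. The demand is saturation without loss of the benzyl ethers, followed by equilibration of C3 to the cis fusion.

17 from 16. The lactone C10–O bond is cut, leaving a methyl ester on C3 and a silyl ether on the C9 oxygen. The C9 oxygen must be masked while C3 is a ketone or an enolate (risk of β-elimination), and unmasking it next to the ester closes the ring by itself. The demand is a desilylation that leaves the benzyl ethers alone.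

16 from 15. The C3–C10 bond is cut. C10 is a single carbon at the carboxyl level, which points to alkoxycarbonylation of an enol triflate. The gain is that C3 returns to the ketone oxidation level. The demand is insertion of the metal into a vinyl C–O bond beside the substituted C2.

15 from 14. The enol O–S bond is cut, giving the C3 ketone. The demand is enolisation toward C4 only, since an enolate toward C2 would expel the C9 oxygen.

14 from 11 and 12. The C3–C4 and C4–C4a bonds are cut and C4 is taken out. Ring B contracts to a five-membered ketone that a Dieckmann closure can make, in which C1/C2 trans is the stable arrangement. The gain is a ring that needs no benzylic methylene chemistry. The demand is that on insertion C4a migrates and C2 does not.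

11 from 10. The C3 carbonyl is traced to a C3 carbinol. This change of oxidation level is forced by the hydride step that precedes it. The demand is a neutral oxidant, because the product is a β-silyloxy ketone with an epimerisable C2.

10 from 9. The O–Si bond on the C9 oxygen is cut. The demand is selectivity for the primary over the secondary benzylic hydroxyl.

9 from 8. C9 and C3 are raised to the ester and ketone level. The reason is that 8 is the direct product of a ring closure. The demand is reduction of both carbonyls without enolate-derived side reactions; the trans C1/C2 relation is frozen at this point.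

8 from 7. The C2–C3 bond is cut (β-keto ester retron). The gain is an acyclic diester with a single stereocentre. The demand is closure of the C2 enolate onto the aryl ester on C4a and equilibration of C2 to trans.

7 from 5 and 6. The bond between C1 and ring C is cut. A β-aryl ester is the retron of a conjugate arylation, and this is the only stereocentre that a chiral reagent has to set. The gain is an achiral enoate and a commercial boronic acid. The demand is enantioface control at a β-carbon flanked by two ortho substituents.

5 from 3 and 4. The C1=C2 double bond is cut. The gain is that C2 and C9 arrive together in 4. The demand is E geometry.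

3 from 2. The two O–CH2Ph bonds are cut. The demand is complete etherification, including the hydrogen-bonded hydroxyl next to the aldehyde.

2 from 1. The C1–C8a bond is cut. A formyl group ortho to a phenol is the retron of a hydroxyl-directed ortho-formylation. The gain is commercial 1, which already holds the three ring A oxygens in the right order and the carbon that becomes C3. The demand is reaction only at the position between the hydroxyl and the ester.

## Other disconnections considered

Alternative 1: The C2–C9 and C3–C10 bonds are cut together, leading back to the C2=C3 alkene of the dihydronaphthalene A1 and to dichloroketene A2. In the forward step A2, made in the flask by zinc dechlorination of the acid chloride, would add by a concerted [2+2] cycloaddition on the face away from ring C. This would give the cis-fused dichlorocyclobutanone A3.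
- In its favour: suprafacial addition makes C9 and C10 cis, and approach anti to ring C makes them trans to it. Both C2 and C3 would be set in one kinetic step, which is better than the chosen plan, where C2 and C3 each rely on an equilibration.
- Against it here: A3 contains a C9–C10 bond that the target lacks. It must be cut again by dechlorination, oxidative cleavage and reduction of both ends. A1 is a skipped diene that can aromatise or move into conjugation under the zinc salts. The plan also leaves C1 unsolved, because A1 must first be obtained as one enantiomer.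
- Comparison: on mechanism it is a pericyclic step against a cationic 1,2-shift. On step economy the steps after A3 are about as many as the six that follow the key step chosen here, so the two are equal there; the cost of A1 decides.

Alternative 2: The C1–C8a and C4–C4a bonds are cut, so ring B comes from a Diels–Alder reaction of the o-quinone A4 (as an aryne equivalent) with the aryl diene A5. Under a chiral Lewis acid bound to both quinone carbonyls, A5 would add across the unsubstituted double bond of A4. Double enolisation would then give the dihydronaphthalenediol A6.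
- In its favour: two small achiral pieces give ring B, the C1 stereocentre and the free catechol in one catalytic step. This is better than the chosen plan in convergence and, combined with alternative 1 (A1 is the bis-benzyl ether of A6), probably in step count.
- Against it here: A4 is a labile quinone that can dimerise or react through its dione unit as a heterodiene. Its two carbonyls polarise the reacting double bond in opposite senses, so the orientation that places ring C next to C8a is not assured. The enantioface control rests on two-point binding alone. A6 can also aromatise under the conditions of its own enolisation.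
- Comparison: the chosen plan is longer but takes the ring A pattern unchanged from 1 and uses only reactions of established regiochemistry. Alternative 2 is shorter on paper but rests on two open selectivity questions.

Alternative 3: Ring A is cut at C4a–C5 and C8–C8a, leading back to the cyclohexenylstannane A7, which carries all three stereocentres, and the chlorocyclobutenone A8. A palladium-catalysed Stille coupling would join C4a to the chlorine-bearing carbon of A8. On warming, the alkenylcyclobutenone would open to a dienylketene, close by 6π electrocyclisation and tautomerise to the phenol A9.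
- In its favour: the positions of the ring A oxygens follow from connectivity alone, which is equal to the chosen plan. The cascade is neutral, and the stereocentres are set on a simple cyclohexene before any arene is present.
- Against it here: A9 carries a methyl ether on the C7 oxygen, whereas the target has a free hydroxyl there. Either a selective demethylation among five aryl methyl ethers or a differently protected partner such as A10 would be needed. A7, with three contiguous stereocentres, must be built without the help ring A gives in the chosen plan (Dieckmann closure, benzylic enolisation). Tin reagents are an added burden.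
- Comparison: the mechanism is elegant and regiospecific, but the stereochemical problem is moved, not solved, and the route is likely to be longer.

Key step: step 9

Assumption: the sense of induction in step 4 is taken from the usual quadrant model of rhodium–BINAP 1,4-additions to (E)-enoates, in which (R)-BINAP delivers the aryl group to the re face of the β-carbon; should the opposite sense be found, (S)-BINAP is used and nothing else changes.

## Route

Step 1
Reactants: 1 methyl 3,4-dihydroxy-5-methoxybenzoate
Product: 2 methyl 2-formyl-3,4-dihydroxy-5-methoxybenzoate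
Conditions: MgCl2 (3 equiv), Et3N (6 equiv), (CH2O)n (8 equiv), MeCN, reflux; 1 M HCl work-up
Reagents that add atoms: paraformaldehyde (as formaldehyde), C=O
Why: Casnati–Skattebøl ortho-formylation: formaldehyde is delivered inside the magnesium phenoxide chelate to the only free position ortho to a hydroxyl (future C8a, between the C8 hydroxyl and the ester), and a second formaldehyde oxidises the benzylic alkoxide to the aldehyde by hydride transfer; the other free position (future C5) has no hydroxyl neighbour and should stay untouched.

Step 2
Reactants: 2 methyl 2-formyl-3,4-dihydroxy-5-methoxybenzoate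
Product: 3 methyl 3,4-bis(benzyloxy)-2-formyl-5-methoxybenzoate
Conditions: BnBr (2.5 equiv), K2CO3 (3 equiv), DMF, 60 °C
Reagents that add atoms: benzyl bromide, BrCc1ccccc1
Why: Williamson ether synthesis on both phenoxides; the hydroxyl hydrogen-bonded to the aldehyde reacts more slowly, hence the excess and the warming, and the aldehyde and the methyl ester are inert to carbonate.

Step 3
Reactants: 3 methyl 3,4-bis(benzyloxy)-2-formyl-5-methoxybenzoate; 4 tert-butyl diethylphosphonoacetate
Product: 5 methyl 3,4-bis(benzyloxy)-2-[(1E)-3-tert-butoxy-3-oxoprop-1-en-1-yl]-5-methoxybenzoate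
Conditions: NaH (1.2 equiv), 4 (1.25 equiv), THF, 0 °C → rt
Reagents that add atoms: none
Why: Horner–Wadsworth–Emmons olefination; the stabilised phosphonate anion should give the (E)-enoate and is neither basic nor nucleophilic enough to attack the aryl methyl ester.

Step 4
Reactants: 5 methyl 3,4-bis(benzyloxy)-2-[(1E)-3-tert-butoxy-3-oxoprop-1-en-1-yl]-5-methoxybenzoate; 6 3,4,5-trimethoxyphenylboronic acid
Product: 7 tert-butyl (3S)-3-[2,3-bis(benzyloxy)-4-methoxy-6-(methoxycarbonyl)phenyl]-3-(3,4,5-trimethoxyphenyl)propanoate
Conditions: Rh(acac)(C2H4)2 (5 mol %), (R)-BINAP (5.5 mol %), 6 (4 equiv), dioxane–H2O (10:1), 100 °C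
Reagents that add atoms: none
Why: Hayashi–Miyaura reaction: transmetalation gives an aryl–rhodium species bound to (R)-BINAP, the enoate inserts with its ester substituent in the open quadrant so that ring C is delivered to the re face of C1 (giving S), and water protonates the oxa-π-allyl rhodium at C2; the tert-butyl ester favours high selectivity and survives the hot aqueous medium.

Step 5
Reactants: 7 tert-butyl (3S)-3-[2,3-bis(benzyloxy)-4-methoxy-6-(methoxycarbonyl)phenyl]-3-(3,4,5-trimethoxyphenyl)propanoate
Product: 8 tert-butyl (2R,3S)-4,5-bis(benzyloxy)-6-methoxy-1-oxo-3-(3,4,5-trimethoxyphenyl)indane-2-carboxylate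
Conditions: KOtBu (2.2 equiv), THF, 0 °C → rt; then 1 M HCl
Reagents that add atoms: none
Why: Dieckmann condensation: the tert-butyl ester enolate at C2 attacks the aryl methyl ester carbonyl (future C3) and the deprotonation of the β-keto ester drives the five-membered ring closure; on acidification C2 is protonated under thermodynamic control, which places the ester trans to ring C on C1, and C1 itself has no acidic hydrogen under these conditions.

Step 6
Reactants: 8 tert-butyl (2R,3S)-4,5-bis(benzyloxy)-6-methoxy-1-oxo-3-(3,4,5-trimethoxyphenyl)indane-2-carboxylate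
Product: 9 (2S,3S)-4,5-bis(benzyloxy)-2-(hydroxymethyl)-6-methoxy-3-(3,4,5-trimethoxyphenyl)indan-1-ol (both epimers at the carbinol carbon)
Conditions: LiAlH4 (4 equiv), THF, −20 °C → rt (8 added to the hydride); NaOH/H2O work-up
Reagents that add atoms: none
Why: Hydride reduction of the ketone and the ester of the β-keto ester in one operation; inverse addition at low temperature keeps carbonyl addition ahead of enolate formation, the trans C1/C2 relation is frozen once C2 is no longer α to a carbonyl, and the configuration of the new carbinol centre does not matter because step 8 removes it.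

Step 7
Reactants: 9 (2S,3S)-4,5-bis(benzyloxy)-2-(hydroxymethyl)-6-methoxy-3-(3,4,5-trimethoxyphenyl)indan-1-ol
Product: 10 (2S,3S)-4,5-bis(benzyloxy)-2-[(tert-butyldiphenylsilyloxy)methyl]-6-methoxy-3-(3,4,5-trimethoxyphenyl)indan-1-ol
Conditions: TBDPSCl (1.05 equiv), imidazole (2 equiv), CH2Cl2, 0 °C
Reagents that add atoms: tert-butyl(chloro)diphenylsilane, CC(C)(C)[Si](Cl)(c1ccccc1)c1ccccc1
Why: The bulky silyl chloride should silylate the primary C9 hydroxyl much faster than the secondary benzylic one flanked by ring A and C2; the tert-butyldiphenylsilyl ether is chosen over a tert-butyldimethylsilyl ether because it withstands BF3·OEt2 and the dilute acid of step 9.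

Step 8
Reactants: 10 (2S,3S)-4,5-bis(benzyloxy)-2-[(tert-butyldiphenylsilyloxy)methyl]-6-methoxy-3-(3,4,5-trimethoxyphenyl)indan-1-ol
Product: 11 (2S,3S)-4,5-bis(benzyloxy)-2-[(tert-butyldiphenylsilyloxy)methyl]-6-methoxy-3-(3,4,5-trimethoxyphenyl)indan-1-one
Conditions: MnO2 (activated, 15 equiv), CH2Cl2, rt
Reagents that add atoms: none
Why: MnO2 oxidises benzylic alcohols selectively under neutral heterogeneous conditions, so the β-silyloxy ketone forms without a base that could epimerise C2 or expel the silyloxy group; the trans 2,3-disubstituted indanone is also the more stable epimer.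

Step 9
Reactants: 11 (2S,3S)-4,5-bis(benzyloxy)-2-[(tert-butyldiphenylsilyloxy)methyl]-6-methoxy-3-(3,4,5-trimethoxyphenyl)indan-1-one; 12 trimethylsilyldiazomethane
Product: 14 (3S,4S)-5,6-bis(benzyloxy)-3-[(tert-butyldiphenylsilyloxy)methyl]-7-methoxy-4-(3,4,5-trimethoxyphenyl)-3,4-dihydronaphthalen-2(1H)-one, via C4-silyl ketone 13 (not isolated)
Conditions: 12 (2.0 equiv, hexanes), BF3·OEt2 (1.5 equiv), CH2Cl2, −78 → −30 °C; then 1 M HCl, THF, 0 °C
Reagents that add atoms: none
Why: BF3 binds the indanone oxygen and makes C3 electrophilic enough, despite its conjugation with the para-oxygenated ring A, for the diazo carbon of 12 to add and give a β-alkoxy diazonium betaine. Loss of N2 is concerted with a 1,2-shift of the substituent antiperiplanar to the C–N bond: the aryl carbon C4a migrates through a bridged, phenonium-like transition state stabilised by the C7 oxygen para to it, whereas C2 is a secondary carbon deactivated by its β-oxygen and hindered by the Me3Si group on the incoming carbon. The shift forms C3–C4 and C4–C4a and enlarges the five-membered ring to ring B, so the ring arises by ring expansion through a 1,2-aryl shift and not by a cyclisation; the closest known reaction type is the Lewis acid-promoted homologation of 1-indanones to 2-tetralones with trimethylsilyldiazomethane, a Büchner–Curtius–Schlotterbeck ring enlargement. The first product is the α-silyl ketone 13, whose bulky silyl group beside the carbonyl shields it from a second insertion, and dilute acid then replaces silicon on C4 by hydrogen. No stereocentre is created in 14, since C4 ends as CH2 and the transient silyl-bearing centre is erased, and C1 and C2 are not touched, so the trans relation set on the indanone is carried over and is also the stable arrangement next to the new ketone. The selectivity needed is aryl over alkyl migration and single over repeated insertion; the first is secured by the electron-rich ring A together with the hindered, oxygen-substituted C2, the second by the silyl group of 12. Low temperature and the robust silyl ether keep BF3 from enolising the ketone toward C2 and expelling the C9 oxygen.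

Step 10
Reactants: 14 (3S,4S)-5,6-bis(benzyloxy)-3-[(tert-butyldiphenylsilyloxy)methyl]-7-methoxy-4-(3,4,5-trimethoxyphenyl)-3,4-dihydronaphthalen-2(1H)-one
Product: 15 (3S,4S)-5,6-bis(benzyloxy)-3-[(tert-butyldiphenylsilyloxy)methyl]-7-methoxy-4-(3,4,5-trimethoxyphenyl)-3,4-dihydronaphthalen-2-yl trifluoromethanesulfonate
Conditions: KN(SiMe3)2 (1.1 equiv), PhNTf2 (1.2 equiv), THF, −78 °C
Reagents that add atoms: N-phenylbis(trifluoromethanesulfonimide), O=S(=O)(N(c1ccccc1)S(=O)(=O)C(F)(F)F)C(F)(F)F
Why: Kinetic and thermodynamic enolisation of a 2-tetralone both go toward the benzylic C4 (styrene-type enolate) and not toward the tertiary C2, and trapping on oxygen gives the C3=C4 enol triflate; the low temperature avoids a C2 enolate that could expel the silyloxy group.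

Step 11
Reactants: 15 (3S,4S)-5,6-bis(benzyloxy)-3-[(tert-butyldiphenylsilyloxy)methyl]-7-methoxy-4-(3,4,5-trimethoxyphenyl)-3,4-dihydronaphthalen-2-yl trifluoromethanesulfonate
Product: 16 methyl (3R,4S)-5,6-bis(benzyloxy)-3-[(tert-butyldiphenylsilyloxy)methyl]-7-methoxy-4-(3,4,5-trimethoxyphenyl)-3,4-dihydronaphthalene-2-carboxylate
Conditions: Pd(PPh3)4 (5 mol %), CO (1 atm), Et3N (3 equiv), MeOH–DMF (1:2), 60 °C
Reagents that add atoms: carbon monoxide, [C-]#[O+]; methanol, CO
Why: Palladium-catalysed alkoxycarbonylation of an enol triflate: oxidative addition to zerovalent palladium, CO insertion and methanolysis of the acylpalladium species attach C10 to C3, and C2 is not involved.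

Step 12
Reactants: 16 methyl (3R,4S)-5,6-bis(benzyloxy)-3-[(tert-butyldiphenylsilyloxy)methyl]-7-methoxy-4-(3,4,5-trimethoxyphenyl)-3,4-dihydronaphthalene-2-carboxylate
Product: 17 (3aR,4S)-5,6-bis(benzyloxy)-7-methoxy-4-(3,4,5-trimethoxyphenyl)-3a,4-dihydronaphtho[2,3-c]furan-1(3H)-one
Conditions: TBAF (1.5 equiv), THF, 0 °C → rt
Reagents that add atoms: none
Why: Fluoride cleaves the Si–O bond and the freed C9 alkoxide attacks the neighbouring methyl ester (5-exo-trig), closing the α-alkylidene γ-lactone with loss of methoxide; C2–H is not acidic in this system, so the stereocentres are unaffected.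

Step 13
Reactants: 17 (3aR,4S)-5,6-bis(benzyloxy)-7-methoxy-4-(3,4,5-trimethoxyphenyl)-3a,4-dihydronaphtho[2,3-c]furan-1(3H)-one
Product: 19 (3aR,4S,9aS)-5,6-bis(benzyloxy)-7-methoxy-4-(3,4,5-trimethoxyphenyl)-3a,4,9,9a-tetrahydronaphtho[2,3-c]furan-1(3H)-one, via trans-fused lactone 18 (not isolated)
Conditions: H2 (1 atm), Rh/Al2O3 (5 wt % Rh), THF, rt; then Ar, KOtBu (0.3 equiv), tBuOH–THF, rt; AcOH quench
Reagents that add atoms: none
Why: Heterogeneous hydrogenation over rhodium should saturate the conjugated C3=C4 bond while leaving aryl benzyl ethers intact, with hydrogen arriving mainly on the face away from ring C to give the trans-fused 18. Catalytic tert-butoxide then epimerises C3 through the lactone enolate to the more stable cis ring fusion (the driving force that turns trans-fused aryltetralin lactones into their cis-fused epimers), which sets C3 (S) under thermodynamic control. C1 and C2 carry no acidic hydrogen and stay as they are.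

Step 14
Reactants: 19 (3aR,4S,9aS)-5,6-bis(benzyloxy)-7-methoxy-4-(3,4,5-trimethoxyphenyl)-3a,4,9,9a-tetrahydronaphtho[2,3-c]furan-1(3H)-one
Product: 20 [(1S,2R,3S)-7,8-bis(benzyloxy)-6-methoxy-1-(3,4,5-trimethoxyphenyl)-1,2,3,4-tetrahydronaphthalene-2,3-diyl]dimethanol
Conditions: LiAlH4 (3 equiv), THF, 0 °C → rt; NaOH/H2O work-up
Reagents that add atoms: none
Why: LiAlH4 reduces the lactone to the C9/C10 diol faster than it could enolise it, and the cis arrangement is in any case the stable one at the lactone stage; benzyl and methyl ethers are inert.

Step 15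
Reactants: 20 [(1S,2R,3S)-7,8-bis(benzyloxy)-6-methoxy-1-(3,4,5-trimethoxyphenyl)-1,2,3,4-tetrahydronaphthalene-2,3-diyl]dimethanol
Product: 21 (6S,7R,8S)-6,7-bis(hydroxymethyl)-3-methoxy-8-(3,4,5-trimethoxyphenyl)-5,6,7,8-tetrahydronaphthalene-1,2-diol
Conditions: H2 (1 atm), Pd/C (10 wt % Pd), EtOAc–MeOH (1:1), rt
Reagents that add atoms: none
Why: Hydrogenolysis of the two aryl benzyl ethers under neutral conditions; no other benzylic C–O bond is present, the catechol is released without base or oxidant, and the product should be obtained by filtration and evaporation under inert gas.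

## Compound list

1 | methyl 3,4-dihydroxy-5-methoxybenzoate | COC(=O)c1cc(O)c(O)c(OC)c1 | starting material
2 | methyl 2-formyl-3,4-dihydroxy-5-methoxybenzoate | COC(=O)c1cc(OC)c(O)c(O)c1C=O | intermediate
3 | methyl 3,4-bis(benzyloxy)-2-formyl-5-methoxybenzoate | COC(=O)c1cc(OC)c(OCc2ccccc2)c(OCc2ccccc2)c1C=O | intermediate
4 | tert-butyl diethylphosphonoacetate | CCOP(=O)(CC(=O)OC(C)(C)C)OCC | starting material
5 | methyl 3,4-bis(benzyloxy)-2-[(1E)-3-tert-butoxy-3-oxoprop-1-en-1-yl]-5-methoxybenzoate | COC(=O)c1cc(OC)c(OCc2ccccc2)c(OCc2ccccc2)c1/C=C/C(=O)OC(C)(C)C | intermediate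
6 | 3,4,5-trimethoxyphenylboronic acid | COc1cc(B(O)O)cc(OC)c1OC | starting material
7 | tert-butyl (3S)-3-[2,3-bis(benzyloxy)-4-methoxy-6-(methoxycarbonyl)phenyl]-3-(3,4,5-trimethoxyphenyl)propanoate | COC(=O)c1cc(OC)c(OCc2ccccc2)c(OCc2ccccc2)c1[C@H](c1cc(OC)c(OC)c(OC)c1)CC(=O)OC(C)(C)C | intermediate
8 | tert-butyl (2R,3S)-4,5-bis(benzyloxy)-6-methoxy-1-oxo-3-(3,4,5-trimethoxyphenyl)indane-2-carboxylate (trans) | COc1cc2c(c(OCc3ccccc3)c1OCc1ccccc1)[C@H](c1cc(OC)c(OC)c(OC)c1)[C@@H](C(=O)OC(C)(C)C)C2=O | intermediate
9 | (2S,3S)-4,5-bis(benzyloxy)-2-(hydroxymethyl)-6-methoxy-3-(3,4,5-trimethoxyphenyl)indan-1-ol (trans at C2/C3; both C1 carbinol epimers) | COc1cc2c(c(OCc3ccccc3)c1OCc1ccccc1)[C@H](c1cc(OC)c(OC)c(OC)c1)[C@@H](CO)C2O | intermediate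
10 | (2S,3S)-4,5-bis(benzyloxy)-2-[(tert-butyldiphenylsilyloxy)methyl]-6-methoxy-3-(3,4,5-trimethoxyphenyl)indan-1-ol (both C1 carbinol epimers) | COc1cc2c(c(OCc3ccccc3)c1OCc1ccccc1)[C@H](c1cc(OC)c(OC)c(OC)c1)[C@@H](CO[Si](c1ccccc1)(c1ccccc1)C(C)(C)C)C2O | intermediate
11 | (2S,3S)-4,5-bis(benzyloxy)-2-[(tert-butyldiphenylsilyloxy)methyl]-6-methoxy-3-(3,4,5-trimethoxyphenyl)indan-1-one (trans) | COc1cc2c(c(OCc3ccccc3)c1OCc1ccccc1)[C@H](c1cc(OC)c(OC)c(OC)c1)[C@@H](CO[Si](c1ccccc1)(c1ccccc1)C(C)(C)C)C2=O | intermediate
12 | trimethylsilyldiazomethane | C[Si](C)(C)C=[N+]=[N-] | starting material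
13 | (3S,4S)-5,6-bis(benzyloxy)-3-[(tert-butyldiphenylsilyloxy)methyl]-7-methoxy-1-(trimethylsilyl)-4-(3,4,5-trimethoxyphenyl)-3,4-dihydronaphthalen-2(1H)-one (either configuration at the silyl-bearing carbon; not isolated) | COc1cc2c(c(OCc3ccccc3)c1OCc1ccccc1)[C@H](c1cc(OC)c(OC)c(OC)c1)[C@@H](CO[Si](c1ccccc1)(c1ccccc1)C(C)(C)C)C(=O)C2[Si](C)(C)C | intermediate
14 | (3S,4S)-5,6-bis(benzyloxy)-3-[(tert-butyldiphenylsilyloxy)methyl]-7-methoxy-4-(3,4,5-trimethoxyphenyl)-3,4-dihydronaphthalen-2(1H)-one | COc1cc2c(c(OCc3ccccc3)c1OCc1ccccc1)[C@H](c1cc(OC)c(OC)c(OC)c1)[C@@H](CO[Si](c1ccccc1)(c1ccccc1)C(C)(C)C)C(=O)C2 | intermediate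
15 | (3S,4S)-5,6-bis(benzyloxy)-3-[(tert-butyldiphenylsilyloxy)methyl]-7-methoxy-4-(3,4,5-trimethoxyphenyl)-3,4-dihydronaphthalen-2-yl trifluoromethanesulfonate | COc1cc2c(c(OCc3ccccc3)c1OCc1ccccc1)[C@H](c1cc(OC)c(OC)c(OC)c1)[C@@H](CO[Si](c1ccccc1)(c1ccccc1)C(C)(C)C)C(OS(=O)(=O)C(F)(F)F)=C2 | intermediate
16 | methyl (3R,4S)-5,6-bis(benzyloxy)-3-[(tert-butyldiphenylsilyloxy)methyl]-7-methoxy-4-(3,4,5-trimethoxyphenyl)-3,4-dihydronaphthalene-2-carboxylate | COc1cc2c(c(OCc3ccccc3)c1OCc1ccccc1)[C@H](c1cc(OC)c(OC)c(OC)c1)[C@@H](CO[Si](c1ccccc1)(c1ccccc1)C(C)(C)C)C(C(=O)OC)=C2 | intermediate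
17 | (3aR,4S)-5,6-bis(benzyloxy)-7-methoxy-4-(3,4,5-trimethoxyphenyl)-3a,4-dihydronaphtho[2,3-c]furan-1(3H)-one | COc1cc2c(c(OCc3ccccc3)c1OCc1ccccc1)[C@H](c1cc(OC)c(OC)c(OC)c1)[C@@H](CO3)C(C3=O)=C2 | intermediate
18 | (3aR,4S,9aR)-5,6-bis(benzyloxy)-7-methoxy-4-(3,4,5-trimethoxyphenyl)-3a,4,9,9a-tetrahydronaphtho[2,3-c]furan-1(3H)-one (trans-fused; not isolated) | COc1cc2c(c(OCc3ccccc3)c1OCc1ccccc1)[C@H](c1cc(OC)c(OC)c(OC)c1)[C@@H](CO3)[C@H](C3=O)C2 | intermediate
19 | (3aR,4S,9aS)-5,6-bis(benzyloxy)-7-methoxy-4-(3,4,5-trimethoxyphenyl)-3a,4,9,9a-tetrahydronaphtho[2,3-c]furan-1(3H)-one (cis-fused) | COc1cc2c(c(OCc3ccccc3)c1OCc1ccccc1)[C@H](c1cc(OC)c(OC)c(OC)c1)[C@@H](CO3)[C@@H](C3=O)C2 | intermediate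
20 | [(1S,2R,3S)-7,8-bis(benzyloxy)-6-methoxy-1-(3,4,5-trimethoxyphenyl)-1,2,3,4-tetrahydronaphthalene-2,3-diyl]dimethanol | COc1cc2c(c(OCc3ccccc3)c1OCc1ccccc1)[C@H](c1cc(OC)c(OC)c(OC)c1)[C@@H](CO)[C@@H](CO)C2 | intermediate
21 | (6S,7R,8S)-6,7-bis(hydroxymethyl)-3-methoxy-8-(3,4,5-trimethoxyphenyl)-5,6,7,8-tetrahydronaphthalene-1,2-diol | COc1cc2c(c(O)c1O)[C@H](c1cc(OC)c(OC)c(OC)c1)[C@@H](CO)[C@@H](CO)C2 | target

## Step count and least certain steps

Total step count: 15. Longest linear sequence: 15 steps (1 to 21); 4, 6 and 12 are commercial.

Step 9 (key step). The most likely failure is slow addition to C3, because the carbonyl is deactivated by conjugation with the para-oxygenated ring A and is flanked by the C2 substituent. At the higher temperature then needed, Lewis acid enolisation toward C2 with loss of the C9 oxygen, or a competing shift of C2 in place of C4a, would take over.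
Fallback: from 11, non-basic methylenation of the ketone with Cp2TiMe2 (toluene, 65 °C) gives the 1-methylideneindane F1. Oxidative rearrangement of F1 with the trivalent iodine reagent PhI(OH)OTs in MeOH follows, in which the same aryl carbon C4a shifts from C3 to the former methylene carbon, and dilute acid hydrolysis of the ketal returns to the route at 14.

Step 1. The most likely failure is sluggish or unclean formylation, because magnesium is tied up in a catecholate chelate and the reacting site is flanked by the ester; long reaction times then favour condensation of the product with more formaldehyde.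
Fallback: from 1, benzylation of the more acidic hydroxyl para to the ester (BnBr 1.05 equiv, KHCO3, DMF) gives methyl 4-(benzyloxy)-3-hydroxy-5-methoxybenzoate F2. The same formylation on this single phenol gives methyl 4-(benzyloxy)-2-formyl-3-hydroxy-5-methoxybenzoate F3, and a second benzylation returns to the route at 3.

Step 4. The most likely failure is low conversion, because insertion at a β-carbon flanked by two ortho substituents is slow and protodeboronation of 6 outruns it; poor facial selectivity is the second risk.
Fallback: from 3, olefination with diethyl {2-oxo-2-[(4R)-2-oxo-4-phenyl-1,3-oxazolidin-3-yl]ethyl}phosphonate gives the enoyl oxazolidinone F4. Addition of 3,4,5-trimethoxyphenylmagnesium bromide with CuBr·SMe2, anti to the phenyl group of the auxiliary in the chelated s-cis conformer, gives the adduct F5. LiOH/H2O2 removes the auxiliary to give the acid F6, and tert-butyl 2,2,2-trichloroacetimidate returns to the route at 7.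

Step 6. The most likely failure is deprotonation of the acidic β-keto ester by the hydride in competition with addition; the enolate that survives ester reduction then leads to elimination at C2/C9.
Fallback: from 8, CF3CO2H removes the tert-butyl group with decarboxylation to give the 3-arylindan-1-one F7. Its lithium enolate (LiN(SiMe3)2, THF, −78 °C) is hydroxymethylated with monomeric formaldehyde anti to ring C to give the trans hydroxymethyl ketone F8, and silylation as in step 7 returns to the route at 11, without passing through 9 and 10.

Step 13. The most likely failures are partial loss of benzyl ethers or slow saturation of an arene on rhodium, and incomplete epimerisation of C3.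
Fallback: from 17, H2 over Pd/C saturates the alkene and removes both benzyl ethers to give the catechol trans-lactone F9. Equilibration with KOtBu (3 equiv, degassed tBuOH–THF, AcOH quench) under strict exclusion of air gives the catechol cis-lactone F10, and LiAlH4 with an acidic work-up returns to the route at 21.

## Further compounds

F1 | step 9 | tert-butyl{[(2R,3S)-4,5-bis(benzyloxy)-6-methoxy-1-methylidene-3-(3,4,5-trimethoxyphenyl)-2,3-dihydro-1H-inden-2-yl]methoxy}diphenylsilane | COc1cc2c(c(OCc3ccccc3)c1OCc1ccccc1)[C@H](c1cc(OC)c(OC)c(OC)c1)[C@@H](CO[Si](c1ccccc1)(c1ccccc1)C(C)(C)C)C2=C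
F2 | step 1 | methyl 4-(benzyloxy)-3-hydroxy-5-methoxybenzoate | COC(=O)c1cc(O)c(OCc2ccccc2)c(OC)c1
F3 | step 1 | methyl 4-(benzyloxy)-2-formyl-3-hydroxy-5-methoxybenzoate | COC(=O)c1cc(OC)c(OCc2ccccc2)c(O)c1C=O
F4 | step 4 | methyl 3,4-bis(benzyloxy)-5-methoxy-2-{(1E)-3-oxo-3-[(4R)-2-oxo-4-phenyl-1,3-oxazolidin-3-yl]prop-1-en-1-yl}benzoate | COC(=O)c1cc(OC)c(OCc2ccccc2)c(OCc2ccccc2)c1/C=C/C(=O)N1C(=O)OC[C@H]1c1ccccc1
F5 | step 4 | methyl 3,4-bis(benzyloxy)-5-methoxy-2-{(1S)-3-oxo-3-[(4R)-2-oxo-4-phenyl-1,3-oxazolidin-3-yl]-1-(3,4,5-trimethoxyphenyl)propyl}benzoate | COC(=O)c1cc(OC)c(OCc2ccccc2)c(OCc2ccccc2)c1[C@H](c1cc(OC)c(OC)c(OC)c1)CC(=O)N1C(=O)OC[C@H]1c1ccccc1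
F6 | step 4 | (3S)-3-[2,3-bis(benzyloxy)-4-methoxy-6-(methoxycarbonyl)phenyl]-3-(3,4,5-trimethoxyphenyl)propanoic acid | COC(=O)c1cc(OC)c(OCc2ccccc2)c(OCc2ccccc2)c1[C@H](c1cc(OC)c(OC)c(OC)c1)CC(=O)O
F7 | step 6 | (3S)-4,5-bis(benzyloxy)-6-methoxy-3-(3,4,5-trimethoxyphenyl)indan-1-one | COc1cc2c(c(OCc3ccccc3)c1OCc1ccccc1)[C@H](c1cc(OC)c(OC)c(OC)c1)CC2=O
F8 | step 6 | (2S,3S)-4,5-bis(benzyloxy)-2-(hydroxymethyl)-6-methoxy-3-(3,4,5-trimethoxyphenyl)indan-1-one | COc1cc2c(c(OCc3ccccc3)c1OCc1ccccc1)[C@H](c1cc(OC)c(OC)c(OC)c1)[C@@H](CO)C2=O
F9 | step 13 | (3aR,4S,9aR)-5,6-dihydroxy-7-methoxy-4-(3,4,5-trimethoxyphenyl)-3a,4,9,9a-tetrahydronaphtho[2,3-c]furan-1(3H)-one | COc1cc2c(c(O)c1O)[C@H](c1cc(OC)c(OC)c(OC)c1)[C@@H](CO3)[C@H](C3=O)C2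
F10 | step 13 | (3aR,4S,9aS)-5,6-dihydroxy-7-methoxy-4-(3,4,5-trimethoxyphenyl)-3a,4,9,9a-tetrahydronaphtho[2,3-c]furan-1(3H)-one | COc1cc2c(c(O)c1O)[C@H](c1cc(OC)c(OC)c(OC)c1)[C@@H](CO3)[C@@H](C3=O)C2
A1 | alternative 1 | (1S)-7,8-bis(benzyloxy)-6-methoxy-1-(3,4,5-trimethoxyphenyl)-1,4-dihydronaphthalene | COc1cc2c(c(OCc3ccccc3)c1OCc1ccccc1)[C@H](c1cc(OC)c(OC)c(OC)c1)C=CC2
A2 | alternative 1 | dichloroketene | O=C=C(Cl)Cl
A3 | alternative 1 | cis-fused 2,2-dichlorocyclobutanone on C2–C3 of the 7,8-bis(benzyloxy)-6-methoxy-1-(3,4,5-trimethoxyphenyl)tetralin (carbonyl carbon on C2; both new carbons trans to ring C) | COc1cc2c(c(OCc3ccccc3)c1OCc1ccccc1)[C@H](c1cc(OC)c(OC)c(OC)c1)[C@@H](C(=O)C3(Cl)Cl)[C@@H]3C2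
A4 | alternative 2 | 3-methoxycyclohexa-3,5-diene-1,2-dione (3-methoxy-o-benzoquinone) | COC1=CC=CC(=O)C1=O
A5 | alternative 2 | 5-[(1E)-buta-1,3-dien-1-yl]-1,2,3-trimethoxybenzene | COc1cc(/C=C/C=C)cc(OC)c1OC
A6 | alternative 2 | (8S)-3-methoxy-8-(3,4,5-trimethoxyphenyl)-5,8-dihydronaphthalene-1,2-diol | COc1cc2c(c(O)c1O)[C@H](c1cc(OC)c(OC)c(OC)c1)C=CC2
A7 | alternative 3 | tributyl[(3R,4R,5S)-4,5-bis(benzyloxymethyl)-3-(3,4,5-trimethoxyphenyl)cyclohex-1-en-1-yl]stannane | CCCC[Sn](CCCC)(CCCC)C1=C[C@H](c2cc(OC)c(OC)c(OC)c2)[C@@H](COCc2ccccc2)[C@@H](COCc2ccccc2)C1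
A8 | alternative 3 | 4-chloro-2,3-dimethoxycyclobut-2-en-1-one | COC1=C(OC)C(=O)C1Cl
A9 | alternative 3 | (6S,7R,8S)-6,7-bis(benzyloxymethyl)-2,3-dimethoxy-8-(3,4,5-trimethoxyphenyl)-5,6,7,8-tetrahydronaphthalen-1-ol | COc1cc2c(c(O)c1OC)[C@H](c1cc(OC)c(OC)c(OC)c1)[C@@H](COCc1ccccc1)[C@@H](COCc1ccccc1)C2
A10 | alternative 3 | 2-(benzyloxy)-4-chloro-3-methoxycyclobut-2-en-1-one | COC1=C(OCc2ccccc2)C(=O)C1Cl
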